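**Retrosynthetic overview**
- Feature: ring B (the 2-aryl ring) carries two neighbouring prenyl-derived C5 units. The one on C3' is closed onto O4' as the 2,2-dimethyl-2H-pyran (chromene) ring; the one on C2' stays an open prenyl group.
- Ring C: O1–C2 by Mitsunobu closure with inversion; C2–C3 by catalytic asymmetric addition of a ring A arylethylzinc reagent to a ring B chromene aldehyde. The C5' phenol travels as its methyl ether and is freed last with thiolate.
- Key disconnection: O4'–C(CH3)2 of the pyran ring, by DDQ dehydrogenation of a 4-hydroxy-2,3-diprenylbenzaldehyde to an o-quinone methide and oxa-6π electrocyclization. Both prenyl groups come from 5,6-dibromovanillin by twofold Stille coupling.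
- Ring A fragment: from 2,4-dihydroxybenzaldehyde; hydroxyethyl arm by Wittig methylenation and hydroboration, 1,1-dimethylallyl group by Claisen rearrangement of the prenyl ether, then the iodide.
- Ring order: rings A and B are bought as arenes; the pyran ring on ring B is closed first (step 5), ring C second (step 15).

Key step: step 5

Numbering: flavan O1, C2–C4, ring A C4a–C8a, ring B primed; fragments keep their own benzaldehyde or phenol numbering.
Assumption: the facial sense of the Ti(OiPr)4/bis(sulfonamide) catalyst is carried over from simple aromatic aldehydes; if the ortho-prenyl aldehyde responds in the opposite sense, the enantiomeric ligand is used.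

**Ring B branch**

Step 1
Reactants: 1 vanillin (4-hydroxy-3-methoxybenzaldehyde)
Product: 3 2,3-dibromo-4-hydroxy-5-methoxybenzaldehyde, via 5-bromovanillin 2 (not isolated)
Conditions: Br2 (2.2 equiv), Fe powder (cat.), NaOAc, AcOH, rt
Reagents that add atoms: bromine, BrBr
Why: Electrophilic aromatic bromination; the first bromine enters ortho to the free phenol and, with FeBr3 formed in the flask, the second enters para to the methoxy group, the position most activated by the remaining donor.

Step 2
Reactants: 3 2,3-dibromo-4-hydroxy-5-methoxybenzaldehyde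
Product: 4 2,3-dibromo-4-formyl-6-methoxyphenyl acetate
Conditions: Ac2O, pyridine, DMAP (cat.), CH2Cl2, rt
Reagents that add atoms: acetic anhydride, CC(=O)OC(C)=O
Why: DMAP-catalysed O-acylation masks the acidic phenol, whose phenoxide would slow oxidative addition in the coupling, and the acetate comes off later under mild base.

Step 3
Reactants: 4 2,3-dibromo-4-formyl-6-methoxyphenyl acetate; 5 tributyl(3-methylbut-2-enyl)stannane (3 equiv)
Product: 7 4-formyl-6-methoxy-2,3-bis(3-methylbut-2-enyl)phenyl acetate, via monoprenylated bromo acetate 6 (not isolated)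
Conditions: Pd(PPh3)4 (10 mol %), DMF, 100 °C
Reagents that add atoms: none
Why: Twofold Stille coupling; both electron-poor aryl bromides add oxidatively to the palladium catalyst (the one ortho to the formyl group first), and transmetalation from the allylic stannane with reductive elimination at the unsubstituted allyl terminus should give the linear prenyl groups.

Step 4
Reactants: 7 4-formyl-6-methoxy-2,3-bis(3-methylbut-2-enyl)phenyl acetate
Product: 8 4-hydroxy-5-methoxy-2,3-bis(3-methylbut-2-enyl)benzaldehyde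
Conditions: K2CO3 (1.2 equiv), MeOH, 0 °C to rt; aq. NH4Cl
Reagents that add atoms: none
Why: Base-mediated methanolysis (transesterification) of the activated aryl acetate frees the C4 phenol without touching the aldehyde or the prenyl groups.

Step 5
Reactants: 8 4-hydroxy-5-methoxy-2,3-bis(3-methylbut-2-enyl)benzaldehyde
Product: 10 8-methoxy-2,2-dimethyl-5-(3-methylbut-2-enyl)-2H-chromene-6-carbaldehyde, via o-quinone methide 9 (not isolated)
Conditions: DDQ (1.1 equiv), toluene, 80 °C
Reagents that add atoms: none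
Why: DDQ forms a charge-transfer complex with the free C4 phenol of 8 and removes hydride from the benzylic, allylic CH2 of the C3 prenyl group, which gives o-quinone methide 9 conjugated with the trisubstituted alkene. The isomer of 9 with the vinyl group cis to the carbonyl then undergoes thermal disrotatory oxa-6π electrocyclization, which forms the O–C(CH3)2 bond, closes the six-membered pyran ring (electrocyclic, formally 6-endo) and restores the arene. The closest known reaction type is the DDQ-mediated dehydrogenative cyclization of ortho-prenylphenols to 2,2-dimethyl-2H-chromenes, which also runs on carbonyl-substituted phenols at elevated temperature. No stereocentre is formed. The step needs site selectivity between the two prenyl groups, and the substrate fixes it: only the C3 prenyl is ortho to the free OH, the C2 prenyl is meta and cannot be drawn into a quinone methide, and the formyl group occupies the para position so that no p-quinone methide can form. Near-stoichiometric DDQ and the loss of the free phenol on cyclization should protect the remaining benzylic CH2 and the new chromene from further oxidation.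

**Ring A branch**

Step 6
Reactants: 11 2,4-dihydroxybenzaldehyde; 12 1-bromo-3-methylbut-2-ene
Product: 13 2-hydroxy-4-(3-methylbut-2-enyloxy)benzaldehyde
Conditions: K2CO3 (1.1 equiv), acetone, rt to 50 °C
Reagents that add atoms: none
Why: Williamson etherification is selective for the 4-OH because the 2-OH is held in a hydrogen bond to the formyl group and is the less acidic and less nucleophilic of the two.

Step 7
Reactants: 13 2-hydroxy-4-(3-methylbut-2-enyloxy)benzaldehyde
Product: 14 4-(3-methylbut-2-enyloxy)-2-(triisopropylsilyloxy)benzaldehyde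
Conditions: TIPSCl, imidazole, DMF, rt
Reagents that add atoms: chlorotriisopropylsilane, CC(C)[Si](Cl)(C(C)C)C(C)C
Why: Silylation of the remaining phenol with the bulky triisopropylsilyl group gives an ether that should withstand the ylide, the borane oxidation and the later thermal step.

Step 8
Reactants: 14 4-(3-methylbut-2-enyloxy)-2-(triisopropylsilyloxy)benzaldehyde
Product: 15 triisopropyl[5-(3-methylbut-2-enyloxy)-2-vinylphenoxy]silane
Conditions: Ph3PCH3Br, KOtBu, THF, 0 °C to rt
Reagents that add atoms: methyltriphenylphosphonium bromide, C[P+](c1ccccc1)(c1ccccc1)c1ccccc1.[Br-]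
Why: Wittig methylenation turns the aldehyde into the styrene needed for anti-Markovnikov hydration.

Step 9
Reactants: 15 triisopropyl[5-(3-methylbut-2-enyloxy)-2-vinylphenoxy]silane
Product: 17 2-[4-(3-methylbut-2-enyloxy)-2-(triisopropylsilyloxy)phenyl]ethanol, via B-alkyl-9-BBN adduct 16 (not isolated)
Conditions: 9-BBN, THF, 0 °C to rt; then NaBO3·4H2O, H2O, rt
Reagents that add atoms: sodium perborate tetrahydrate, [Na+].[Na+].O[B-]1(O)OO[B-](O)(O)OO1.O.O.O.O.O.O
Why: Hydroboration with the bulky 9-BBN places boron on the terminal carbon of the monosubstituted styrene and leaves the trisubstituted prenyl ether alkene alone, and the mild perborate oxidation replaces boron by OH without cleaving the aryl silyl ether.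

Step 10
Reactants: 17 2-[4-(3-methylbut-2-enyloxy)-2-(triisopropylsilyloxy)phenyl]ethanol
Product: 19 4-(2-hydroxyethyl)-2-(2-methylbut-3-en-2-yl)-5-(triisopropylsilyloxy)phenol, via ortho-dienone 18 (not isolated)
Conditions: PhNEt2, 190 °C, sealed tube, Ar
Reagents that add atoms: none
Why: Aromatic Claisen ([3,3]-sigmatropic) rearrangement delivers the dimethyl-substituted allyl terminus to the free, less hindered ortho carbon (the other ortho carbon lies between two oxygen substituents), tautomerization of dienone 18 gives the phenol with the 1,1-dimethylallyl group, and the blocked para position rules out a following Cope shift.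

Step 11
Reactants: 19 4-(2-hydroxyethyl)-2-(2-methylbut-3-en-2-yl)-5-(triisopropylsilyloxy)phenol
Product: 20 4-(2-iodoethyl)-2-(2-methylbut-3-en-2-yl)-5-(triisopropylsilyloxy)phenol
Conditions: PPh3, I2, imidazole, CH2Cl2, 0 °C (PPh3 and I2 premixed)
Reagents that add atoms: iodine, II
Why: Appel-type iodination activates only the primary alcohol as its oxyphosphonium salt for SN2 displacement by iodide, while the hindered phenol stays free, as in the iodination of tyrosol.

Step 12
Reactants: 20 4-(2-iodoethyl)-2-(2-methylbut-3-en-2-yl)-5-(triisopropylsilyloxy)phenol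
Product: 21 tert-butyl[4-(2-iodoethyl)-2-(2-methylbut-3-en-2-yl)-5-(triisopropylsilyloxy)phenoxy]dimethylsilane
Conditions: TBSOTf, 2,6-lutidine, CH2Cl2, 0 °C
Reagents that add atoms: tert-butyldimethylsilyl trifluoromethanesulfonate, CC(C)(C)[Si](C)(C)OS(=O)(=O)C(F)(F)F
Why: The silyl triflate with a hindered pyridine base silylates the phenol next to the quaternary carbon, where the chloride would be too slow, and the primary iodide is inert to these conditions.

**Fragment union and end game**

Step 13
Reactants: 21 tert-butyl[4-(2-iodoethyl)-2-(2-methylbut-3-en-2-yl)-5-(triisopropylsilyloxy)phenoxy]dimethylsilane (about 4 equiv); 10 8-methoxy-2,2-dimethyl-5-(3-methylbut-2-enyl)-2H-chromene-6-carbaldehyde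
Product: 23 (1R)-3-[4-(tert-butyldimethylsilyloxy)-5-(2-methylbut-3-en-2-yl)-2-(triisopropylsilyloxy)phenyl]-1-[8-methoxy-2,2-dimethyl-5-(3-methylbut-2-enyl)-2H-chromen-6-yl]propan-1-ol, via bis(arylethyl)zinc 22 (not isolated)
Conditions: Et2Zn (neat), CuI (cat.), 50 °C, then EtI and excess Et2Zn removed in vacuo; Ti(OiPr)4, (1S,2S)-1,2-bis(trifluoromethanesulfonamido)cyclohexane (8 mol %), toluene, −20 °C, then 10; aq. NH4Cl
Reagents that add atoms: none
Why: Iodine–zinc exchange gives the functionalized dialkylzinc 22, and its Ti(OiPr)4/chiral bis(sulfonamide)-catalysed 1,2-addition to the aryl aldehyde sets the carbinol centre; the (1S,2S)-ligand is expected to direct the alkyl group to the Re face and give the (R)-alcohol, by analogy with the (1R,2R)-ligand, which gives (S)-1-phenylpropanol from benzaldehyde and Et2Zn.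

Step 14
Reactants: 23 the (1R)-bis-silyl carbinol
Product: 24 4-{(3R)-3-hydroxy-3-[8-methoxy-2,2-dimethyl-5-(3-methylbut-2-enyl)-2H-chromen-6-yl]propyl}-6-(2-methylbut-3-en-2-yl)benzene-1,3-diol
Conditions: TBAF (2.5 equiv), THF, 0 °C; aq. NH4Cl
Reagents that add atoms: none
Why: Fluoride cleaves both aryl silyl ethers, while the carbinol, the alkenes and the methyl ether are inert to TBAF.

Step 15
Reactants: 24 the (3R)-triol
Product: 26 (2S)-2-[8-methoxy-2,2-dimethyl-5-(3-methylbut-2-enyl)-2H-chromen-6-yl]-6-(2-methylbut-3-en-2-yl)chroman-7-ol, via alkoxyphosphonium phenoxide 25 (not isolated)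
Conditions: PPh3, DIAD, toluene (0.01 M), 0 °C
Reagents that add atoms: none
Why: Intramolecular Mitsunobu etherification; the carbinol is activated as oxyphosphonium ion 25 and displaced by the neighbouring ortho phenoxide in a 6-exo-tet SN2 closure with inversion, (R)-carbinol to (2S)-flavan, while the second phenol, flanked by the quaternary carbon and able to react only between molecules, should not compete at high dilution, and toluene at 0 °C disfavours ionization of the p-alkoxybenzylic centre.

Step 16
Reactants: 26 the (2S)-flavan 5'-methyl ether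
Product: 27 kazinol H, (2S)-2-[8-hydroxy-2,2-dimethyl-5-(3-methylbut-2-enyl)-2H-chromen-6-yl]-6-(2-methylbut-3-en-2-yl)chroman-7-ol
Conditions: NaSEt (excess), DMF, 130 °C; aq. NH4Cl
Reagents that add atoms: none
Why: SN2 attack of ethanethiolate on the methyl group of the aryl methyl ether (thiolate O-demethylation) frees the C5' phenol under non-acidic conditions, so the chromene, the prenyl and 1,1-dimethylallyl groups and the C2 stereocentre should stay untouched.

**Compound list**

1 | vanillin (4-hydroxy-3-methoxybenzaldehyde) | COc1cc(C=O)ccc1O | starting material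
2 | 5-bromovanillin (3-bromo-4-hydroxy-5-methoxybenzaldehyde) | COc1cc(C=O)cc(Br)c1O | intermediate
3 | 2,3-dibromo-4-hydroxy-5-methoxybenzaldehyde | COc1cc(C=O)c(Br)c(Br)c1O | intermediate
4 | 2,3-dibromo-4-formyl-6-methoxyphenyl acetate | COc1cc(C=O)c(Br)c(Br)c1OC(C)=O | intermediate
5 | tributyl(3-methylbut-2-enyl)stannane | CCCC[Sn](CCCC)(CCCC)CC=C(C)C | starting material
6 | 2-bromo-4-formyl-6-methoxy-3-(3-methylbut-2-enyl)phenyl acetate | COc1cc(C=O)c(CC=C(C)C)c(Br)c1OC(C)=O | intermediate
7 | 4-formyl-6-methoxy-2,3-bis(3-methylbut-2-enyl)phenyl acetate | COc1cc(C=O)c(CC=C(C)C)c(CC=C(C)C)c1OC(C)=O | intermediate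
8 | 4-hydroxy-5-methoxy-2,3-bis(3-methylbut-2-enyl)benzaldehyde | COc1cc(C=O)c(CC=C(C)C)c(CC=C(C)C)c1O | intermediate
9 | o-quinone methide of 8 (C4 carbonyl, exocyclic 3-methylbut-2-enylidene on C3) | COC1=CC(C=O)=C(CC=C(C)C)C(=CC=C(C)C)C1=O | intermediate
10 | 8-methoxy-2,2-dimethyl-5-(3-methylbut-2-enyl)-2H-chromene-6-carbaldehyde | COc1cc(C=O)c(CC=C(C)C)c2c1OC(C)(C)C=C2 | intermediate
11 | 2,4-dihydroxybenzaldehyde | O=Cc1ccc(O)cc1O | starting material
12 | 1-bromo-3-methylbut-2-ene | CC(C)=CCBr | starting material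
13 | 2-hydroxy-4-(3-methylbut-2-enyloxy)benzaldehyde | CC(C)=CCOc1ccc(C=O)c(O)c1 | intermediate
14 | 4-(3-methylbut-2-enyloxy)-2-(triisopropylsilyloxy)benzaldehyde | CC(C)=CCOc1ccc(C=O)c(O[Si](C(C)C)(C(C)C)C(C)C)c1 | intermediate
15 | triisopropyl[5-(3-methylbut-2-enyloxy)-2-vinylphenoxy]silane | C=Cc1ccc(OCC=C(C)C)cc1O[Si](C(C)C)(C(C)C)C(C)C | intermediate
16 | 9-{2-[4-(3-methylbut-2-enyloxy)-2-(triisopropylsilyloxy)phenyl]ethyl}-9-borabicyclo[3.3.1]nonane | CC(C)=CCOc1ccc(CCB2C3CCCC2CCC3)c(O[Si](C(C)C)(C(C)C)C(C)C)c1 | intermediate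
17 | 2-[4-(3-methylbut-2-enyloxy)-2-(triisopropylsilyloxy)phenyl]ethanol | CC(C)=CCOc1ccc(CCO)c(O[Si](C(C)C)(C(C)C)C(C)C)c1 | intermediate
18 | 4-(2-hydroxyethyl)-6-(2-methylbut-3-en-2-yl)-3-(triisopropylsilyloxy)cyclohexa-2,4-dienone | C=CC(C)(C)C1C=C(CCO)C(O[Si](C(C)C)(C(C)C)C(C)C)=CC1=O | intermediate
19 | 4-(2-hydroxyethyl)-2-(2-methylbut-3-en-2-yl)-5-(triisopropylsilyloxy)phenol | C=CC(C)(C)c1cc(CCO)c(O[Si](C(C)C)(C(C)C)C(C)C)cc1O | intermediate
20 | 4-(2-iodoethyl)-2-(2-methylbut-3-en-2-yl)-5-(triisopropylsilyloxy)phenol | C=CC(C)(C)c1cc(CCI)c(O[Si](C(C)C)(C(C)C)C(C)C)cc1O | intermediate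
21 | tert-butyl[4-(2-iodoethyl)-2-(2-methylbut-3-en-2-yl)-5-(triisopropylsilyloxy)phenoxy]dimethylsilane | C=CC(C)(C)c1cc(CCI)c(O[Si](C(C)C)(C(C)C)C(C)C)cc1O[Si](C)(C)C(C)(C)C | intermediate
22 | bis{2-[4-(tert-butyldimethylsilyloxy)-5-(2-methylbut-3-en-2-yl)-2-(triisopropylsilyloxy)phenyl]ethyl}zinc | C=CC(C)(C)c1cc(CC[Zn]CCc2cc(C(C)(C)C=C)c(O[Si](C)(C)C(C)(C)C)cc2O[Si](C(C)C)(C(C)C)C(C)C)c(O[Si](C(C)C)(C(C)C)C(C)C)cc1O[Si](C)(C)C(C)(C)C | intermediate
23 | (1R)-3-[4-(tert-butyldimethylsilyloxy)-5-(2-methylbut-3-en-2-yl)-2-(triisopropylsilyloxy)phenyl]-1-[8-methoxy-2,2-dimethyl-5-(3-methylbut-2-enyl)-2H-chromen-6-yl]propan-1-ol | C=CC(C)(C)c1cc(CC[C@@H](O)c2cc(OC)c3OC(C)(C)C=Cc3c2CC=C(C)C)c(O[Si](C(C)C)(C(C)C)C(C)C)cc1O[Si](C)(C)C(C)(C)C | intermediate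
24 | 4-{(3R)-3-hydroxy-3-[8-methoxy-2,2-dimethyl-5-(3-methylbut-2-enyl)-2H-chromen-6-yl]propyl}-6-(2-methylbut-3-en-2-yl)benzene-1,3-diol | C=CC(C)(C)c1cc(CC[C@@H](O)c2cc(OC)c3OC(C)(C)C=Cc3c2CC=C(C)C)c(O)cc1O | intermediate
25 | alkoxy(triphenyl)phosphonium phenoxide of 24 (P on the carbinol oxygen, (R) centre unchanged) | C=CC(C)(C)c1cc(CC[C@@H](O[P+](c2ccccc2)(c2ccccc2)c2ccccc2)c2cc(OC)c3OC(C)(C)C=Cc3c2CC=C(C)C)c([O-])cc1O | intermediate
26 | (2S)-2-[8-methoxy-2,2-dimethyl-5-(3-methylbut-2-enyl)-2H-chromen-6-yl]-6-(2-methylbut-3-en-2-yl)chroman-7-ol | C=CC(C)(C)c1cc2c(cc1O)O[C@H](c1cc(OC)c3c(c1CC=C(C)C)C=CC(C)(C)O3)CC2 | intermediate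
27 | kazinol H, (2S)-2-[8-hydroxy-2,2-dimethyl-5-(3-methylbut-2-enyl)-2H-chromen-6-yl]-6-(2-methylbut-3-en-2-yl)chroman-7-ol | C=CC(C)(C)c1cc2c(cc1O)O[C@H](c1cc(O)c3c(c1CC=C(C)C)C=CC(C)(C)O3)CC2 | target

**Step count**

Total: 16 steps (5 on the ring B branch, 7 on the ring A branch, 4 after fragment union).
Longest linear sequence: 11 steps (steps 6 to 16, from 2,4-dihydroxybenzaldehyde 11).

**Steps most likely to fail**

1. Step 13. The iodine–zinc exchange on the heavy, doubly silylated iodide may stay incomplete, part of the dialkylzinc may be lost when Et2Zn is stripped off, and the addition to the ortho-substituted, electron-rich aldehyde may be slow or poorly face-selective. The fallback replaces the catalytic asymmetric alkylation by a stoichiometric addition followed by a catalytic asymmetric ketone reduction. It sets out from 21 and 10. Iodine–lithium exchange on 21 (t-BuLi, Et2O–pentane, −78 °C) would give the primary organolithium F1, which adds to 10 to give the racemic carbinol F2. Oxidation with Dess–Martin periodinane (NaHCO3, CH2Cl2) would give the aryl ketone F3. Corey–Bakshi–Shibata reduction with (S)-2-methyl-CBS-oxazaborolidine and catecholborane (toluene, −78 °C; catecholborane because it should leave the vinyl group alone at this temperature) should give the (R)-carbinol 23, where the route is rejoined.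

2. Step 5. Hydride abstraction from the formyl-deactivated phenol may be sluggish, oxidation may start at the CH2 of the C2 prenyl group (para to the methoxy group), or the chromene may be oxidized further. The fallback builds the pyran ring by the propargyl ether rearrangement before the open prenyl group is introduced. It sets out from vanillin 1. Acetylation (Ac2O, pyridine) gives vanillin acetate F4, and bromination (Br2, KBr, H2O), now directed para to the methoxy group, gives the bromo acetate F5. Methanolysis (K2CO3, MeOH) gives 6-bromovanillin F6, and O-alkylation with 3-chloro-3-methylbut-1-yne (K2CO3, KI, CuI (cat.), acetone, reflux) gives the aryl 1,1-dimethylpropargyl ether F7. Heating (PhNEt2, 180 °C) should bring about propargyl Claisen rearrangement, 1,5-hydrogen shift and oxa-6π closure at the only free ortho carbon, giving the bromochromene aldehyde F8. A single Stille coupling of F8 with 5 (Pd(PPh3)4, DMF, 100 °C), at a bromide activated by the ortho formyl group, returns to 10.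

3. Step 10. On the electron-rich, non-activated ether the long heating may cleave the prenyl group (loss of isoprene), bring on an abnormal Claisen rearrangement of the product, or move the silyl group to the free primary alcohol. The fallback moves the sigmatropic step to the formyl-activated ether and builds the two-carbon arm afterwards by one-carbon homologation, since hydroboration is no longer possible once the vinyl group is present. It sets out from 14. Heating 14 (PhNEt2, 190 °C) would give the 1,1-dimethylallyl hydroxy aldehyde F9, and silylation (TBSOTf, 2,6-lutidine, CH2Cl2) gives the bis-silyl aldehyde F10. Wittig reaction with methoxymethylenetriphenylphosphorane ((methoxymethyl)triphenylphosphonium chloride, KOtBu, THF, 0 °C) gives the enol ether F11, and mild hydrolysis (aq. HCl, THF, rt) gives the arylacetaldehyde F12. Reduction (NaBH4, MeOH, 0 °C) gives the arylethanol F13, and iodination (PPh3, I2, imidazole, CH2Cl2) returns to 21.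

**Further compounds**

F1 | step 13 | {2-[4-(tert-butyldimethylsilyloxy)-5-(2-methylbut-3-en-2-yl)-2-(triisopropylsilyloxy)phenyl]ethyl}lithium | [Li]CCc1cc(C(C)(C)C=C)c(O[Si](C)(C)C(C)(C)C)cc1O[Si](C(C)C)(C(C)C)C(C)C
F2 | step 13 | racemic 3-[4-(tert-butyldimethylsilyloxy)-5-(2-methylbut-3-en-2-yl)-2-(triisopropylsilyloxy)phenyl]-1-[8-methoxy-2,2-dimethyl-5-(3-methylbut-2-enyl)-2H-chromen-6-yl]propan-1-ol | C=CC(C)(C)c1cc(CCC(O)c2cc(OC)c3OC(C)(C)C=Cc3c2CC=C(C)C)c(O[Si](C(C)C)(C(C)C)C(C)C)cc1O[Si](C)(C)C(C)(C)C
F3 | step 13 | 3-[4-(tert-butyldimethylsilyloxy)-5-(2-methylbut-3-en-2-yl)-2-(triisopropylsilyloxy)phenyl]-1-[8-methoxy-2,2-dimethyl-5-(3-methylbut-2-enyl)-2H-chromen-6-yl]propan-1-one | C=CC(C)(C)c1cc(CCC(=O)c2cc(OC)c3OC(C)(C)C=Cc3c2CC=C(C)C)c(O[Si](C(C)C)(C(C)C)C(C)C)cc1O[Si](C)(C)C(C)(C)C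
F4 | step 5 | 4-formyl-2-methoxyphenyl acetate | COc1cc(C=O)ccc1OC(C)=O
F5 | step 5 | 5-bromo-4-formyl-2-methoxyphenyl acetate | COc1cc(C=O)c(Br)cc1OC(C)=O
F6 | step 5 | 2-bromo-4-hydroxy-5-methoxybenzaldehyde | COc1cc(C=O)c(Br)cc1O
F7 | step 5 | 2-bromo-5-methoxy-4-(2-methylbut-3-yn-2-yloxy)benzaldehyde | COc1cc(C=O)c(Br)cc1OC(C)(C)C#C
F8 | step 5 | 5-bromo-8-methoxy-2,2-dimethyl-2H-chromene-6-carbaldehyde | COc1cc(C=O)c(Br)c2c1OC(C)(C)C=C2
F9 | step 10 | 4-hydroxy-5-(2-methylbut-3-en-2-yl)-2-(triisopropylsilyloxy)benzaldehyde | C=CC(C)(C)c1cc(C=O)c(O[Si](C(C)C)(C(C)C)C(C)C)cc1O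
F10 | step 10 | 4-(tert-butyldimethylsilyloxy)-5-(2-methylbut-3-en-2-yl)-2-(triisopropylsilyloxy)benzaldehyde | C=CC(C)(C)c1cc(C=O)c(O[Si](C(C)C)(C(C)C)C(C)C)cc1O[Si](C)(C)C(C)(C)C
F11 | step 10 | tert-butyl[4-(2-methoxyvinyl)-2-(2-methylbut-3-en-2-yl)-5-(triisopropylsilyloxy)phenoxy]dimethylsilane (E/Z mixture) | C=CC(C)(C)c1cc(C=COC)c(O[Si](C(C)C)(C(C)C)C(C)C)cc1O[Si](C)(C)C(C)(C)C
F12 | step 10 | 2-[4-(tert-butyldimethylsilyloxy)-5-(2-methylbut-3-en-2-yl)-2-(triisopropylsilyloxy)phenyl]acetaldehyde | C=CC(C)(C)c1cc(CC=O)c(O[Si](C(C)C)(C(C)C)C(C)C)cc1O[Si](C)(C)C(C)(C)C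
F13 | step 10 | 2-[4-(tert-butyldimethylsilyloxy)-5-(2-methylbut-3-en-2-yl)-2-(triisopropylsilyloxy)phenyl]ethanol | C=CC(C)(C)c1cc(CCO)c(O[Si](C(C)C)(C(C)C)C(C)C)cc1O[Si](C)(C)C(C)(C)C
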